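**Retrosynthetic overview**
- Lower half: (+)-catechin 1 supplies the 2,3-trans unit; O-benzylation (2) and an ester C–O disconnection to para-(benzyloxy)benzoic acid 3 give the C8 nucleophile 4.
- Upper half: (−)-epicatechin 5 supplies the 2,3-cis unit; only O-benzylation (6) precedes the key step.
- Key disconnection: the C4–C8 interflavan bond, cut as a C–H/C–H pair. As in the presumed biosynthesis, the extension unit reacts as a flavan-4-yl cation (quinone methide); it is made from 6 by hydride abstraction with DDQ (adduct 7) and captured by C8 of 4 in the same flask (8, sets C4). Removal of nine benzyl groups then gives 9.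
- Rings: no ring is closed in the flask. Both pyran rings (ring C of each unit) come closed in 1 and 5, as the plant's chalcone-to-flavan pathway made them, and are never opened.

Assumption: the target is read with the 4-hydroxybenzoate on the 3-OH of the lower (catechin) unit (upper 2R,3R,4R; lower 2R,3S), and 1, 3 and 5 are bought.

**Route**

Step 1
Reactants: 1 (+)-catechin
Product: 2 tetra-O-benzyl-(+)-catechin (benzyl ethers at O5/O7/O3'/O4'; 3-OH free; 2R,3S)
Conditions: BnBr (4.4 equiv.), K2CO3 (4.6 equiv.), DMF, 0 °C → rt, Ar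
Reagents that add atoms: benzyl bromide, BrCc1ccccc1
Why: Williamson ether synthesis: K2CO3 deprotonates only the four phenols, not the secondary 3-OH, so the phenoxides are benzylated chemoselectively and no stereocentre is touched.

Step 2
Reactants: 2 tetra-O-benzyl-(+)-catechin; 3 para-(benzyloxy)benzoic acid (1.5 equiv.)
Product: 4 tetra-O-benzyl-(+)-catechin 3-O-[para-(benzyloxy)benzoate] (2R,3S)
Conditions: DCC (1.6 equiv.), 4-(dimethylamino)pyridine (0.3 equiv.), CH2Cl2, 0 °C → rt
Reagents that add atoms: none
Why: Steglich esterification: the carbodiimide-activated acid is transferred by the pyridine catalyst to the only free hydroxyl, the equatorial 3-OH, with retention at C3 because the alcohol C–O bond is not broken.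

Step 3
Reactants: 5 (−)-epicatechin
Product: 6 tetra-O-benzyl-(−)-epicatechin (benzyl ethers at O5/O7/O3'/O4'; 3-OH free; 2R,3R)
Conditions: BnBr (4.4 equiv.), K2CO3 (4.6 equiv.), DMF, 0 °C → rt, Ar
Reagents that add atoms: benzyl bromide, BrCc1ccccc1
Why: Williamson ether synthesis as in step 1, kept at or below room temperature under argon so that base-induced C2 epimerisation (through the ring B quinone methide) does not compete before the 4'-OH is capped.

Step 4
Reactants: 6 tetra-O-benzyl-(−)-epicatechin; 4 tetra-O-benzyl-(+)-catechin 3-O-[para-(benzyloxy)benzoate] (2.5 equiv.; excess recovered)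
Product: 8 nona-O-benzyl dimer (upper 2R,3R,4R; lower 2R,3S), via 4β-aryloxy DDQ adduct 7 (not isolated)
Conditions: DDQ (1.0 equiv.), 4 Å MS, CH2Cl2, 0 °C → rt (6 added slowly to the DDQ); then 4, Me3SiOTf (0.2 equiv.), −78 → −40 °C; Et3N
Reagents that add atoms: none
Why: Proposed new method: hydride abstraction from C4 of 6 by DDQ is the first event of the known DDQ/alcohol 4-alkoxylation of benzylated flavan-3-ols, and with no alcohol present the benzyl-masked quinone methide cation should collapse with its DDQH counter-anion to adduct 7, whose leaving group (pKa about 5) is acetate-like, so catalytic Me3SiOTf re-ionises it at −78 °C and C8 of 4 (C6 is flanked by two benzyloxy groups) attacks in a Friedel–Crafts alkylation from the β-face, anti to the α-oriented 2-aryl and 3-OH groups, which sets C4 as R (3,4-trans); the DDQ is spent before 4 enters, so the C4 methylene of the nucleophile never meets the oxidant, and the remaining C4–H of 8 is quasi-equatorial and a poor hydride donor; the closest known reaction types are the Lewis-acid coupling of isolated 4-alkoxy- or 4-acyloxyflavans with flavan-3-ol nucleophiles and the sequential DDQ oxidation/nucleophile addition (cross-dehydrogenative coupling) of isochromans.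

Step 5
Reactants: 8 nona-O-benzyl dimer
Product: 9 the target CNP0288594.1, ester on the lower unit (upper 2R,3R,4R; lower 2R,3S)
Conditions: H2 (1 atm), Pd(OH)2/C (20 wt%), THF/MeOH/H2O (20:1:1), rt
Reagents that add atoms: none
Why: Catalytic hydrogenolysis cleaves all nine aryl benzyl ethers to toluene under neutral conditions, while the alkyl benzoate, the interflavan C–C bond and the five stereocentres are not affected.

**Compound list**

1 | (+)-catechin, (2R,3S)-2-(3,4-dihydroxyphenyl)chroman-3,5,7-triol | O[C@H]1Cc2c(O)cc(O)cc2O[C@@H]1c1ccc(O)c(O)c1 | starting material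

2 | 5,7,3',4'-tetra-O-benzyl-(+)-catechin (2R,3S) | O[C@H]1Cc2c(OCc3ccccc3)cc(OCc3ccccc3)cc2O[C@@H]1c1ccc(OCc2ccccc2)c(OCc2ccccc2)c1 | intermediate

3 | para-(benzyloxy)benzoic acid | OC(=O)c1ccc(OCc2ccccc2)cc1 | starting material

4 | 5,7,3',4'-tetra-O-benzyl-(+)-catechin 3-O-[4-(benzyloxy)benzoate] (2R,3S) | O=C(O[C@H]1Cc2c(OCc3ccccc3)cc(OCc3ccccc3)cc2O[C@@H]1c1ccc(OCc2ccccc2)c(OCc2ccccc2)c1)c1ccc(OCc2ccccc2)cc1 | intermediate

5 | (−)-epicatechin, (2R,3R)-2-(3,4-dihydroxyphenyl)chroman-3,5,7-triol | O[C@@H]1Cc2c(O)cc(O)cc2O[C@@H]1c1ccc(O)c(O)c1 | starting material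

6 | 5,7,3',4'-tetra-O-benzyl-(−)-epicatechin (2R,3R) | O[C@@H]1Cc2c(OCc3ccccc3)cc(OCc3ccccc3)cc2O[C@@H]1c1ccc(OCc2ccccc2)c(OCc2ccccc2)c1 | intermediate

7 | 4β-(2,3-dichloro-5,6-dicyano-4-hydroxyphenoxy)-5,7,3',4'-tetra-O-benzyl-(−)-epicatechin (2R,3S,4S; 2,3-cis-3,4-trans; in equilibrium with its ion pair) | N#Cc1c(C#N)c(O)c(Cl)c(Cl)c1O[C@H]1c2c(OCc3ccccc3)cc(OCc3ccccc3)cc2O[C@H](c2ccc(OCc3ccccc3)c(OCc3ccccc3)c2)[C@@H]1O | intermediate

8 | nona-O-benzyl derivative of the target (upper 2R,3R,4R; lower 2R,3S) | O=C(O[C@H]1Cc2c(OCc3ccccc3)cc(OCc3ccccc3)c([C@H]3c4c(OCc5ccccc5)cc(OCc5ccccc5)cc4O[C@H](c4ccc(OCc5ccccc5)c(OCc5ccccc5)c4)[C@@H]3O)c2O[C@@H]1c1ccc(OCc2ccccc2)c(OCc2ccccc2)c1)c1ccc(OCc2ccccc2)cc1 | intermediate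

9 | target, ester on the catechin unit (upper 2R,3R,4R; lower 2R,3S) | O=C(O[C@H]1Cc2c(O)cc(O)c([C@H]3c4c(O)cc(O)cc4O[C@H](c4ccc(O)c(O)c4)[C@@H]3O)c2O[C@@H]1c1ccc(O)c(O)c1)c1ccc(O)cc1 | target

**Step count and risks**

Total step count: 5. Longest linear sequence: 4 steps (steps 1, 2, 4, 5 from (+)-catechin); the epicatechin branch is 3 steps (3, 4, 5).

The three steps most likely to fail:

1. Step 4 (oxidative coupling). Adduct 7 may self-condense with unreacted 6 before the nucleophile is added, or may re-ionise poorly. The fallback isolates an electrophile with a conventional leaving group. It sets out from 6: DDQ (2 equiv.) and 2-ethoxyethanol in CH2Cl2 at rt trap the same cation as 4β-(2-ethoxyethoxy)-5,7,3',4'-tetra-O-benzyl-(−)-epicatechin F1. This ether is chromatographed and then condensed with 4 (Me3SiOTf, CH2Cl2, −78 °C), and the fallback comes back to the route at 8.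

2. Step 3 (benzylation of epicatechin). C-benzylation and partial C2 epimerisation can lower the yield, and 5 is the costliest input. The fallback inverts C3 of the catechin series instead. It sets out from 2: Dess–Martin periodinane (CH2Cl2, rt) oxidises the 3-OH to (2R)-5,7-bis(benzyloxy)-2-[3,4-bis(benzyloxy)phenyl]chroman-3-one F2. LiBH(s-Bu)3 (THF, −78 °C) then delivers hydride to the face opposite the 2-aryl group, giving the 2,3-cis alcohol, and the fallback comes back to the route at 6. Both halves then derive from 1.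

3. Step 5 (nine-fold hydrogenolysis). The reaction may stall if traces of chlorinated or nitrile residues from step 4 poison the palladium, or it may over-reduce by opening the benzylic C2–O1 bond. The fallback replaces hydrogenolysis by heterolytic ether cleavage. It sets out from 8: BCl3 with pentamethylbenzene as benzyl-cation scavenger (CH2Cl2, −78 °C, MeOH quench, kept cold to spare the acid-labile interflavan bond) removes the aryl benzyl ethers and leaves the benzoate. It comes back to the route at 9, and no compound outside the list is made (F0).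

**Further compounds**

F1 | step 4 | 4β-(2-ethoxyethoxy)-5,7,3',4'-tetra-O-benzyl-(−)-epicatechin (2R,3R,4S) | CCOCCO[C@H]1c2c(OCc3ccccc3)cc(OCc3ccccc3)cc2O[C@H](c2ccc(OCc3ccccc3)c(OCc3ccccc3)c2)[C@@H]1O
F2 | step 3 | (2R)-5,7-bis(benzyloxy)-2-[3,4-bis(benzyloxy)phenyl]chroman-3-one | O=C1Cc2c(OCc3ccccc3)cc(OCc3ccccc3)cc2O[C@@H]1c1ccc(OCc2ccccc2)c(OCc2ccccc2)c1
F0 | step 5 | none | none
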